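**Retrosynthetic overview**

- The route rests on the benzene ring C3a–C4–C5–C6–C7–C7a of the phthalide, which carries oxygen at C5 and C7 and the carboxyl carbon C1 on C7a. This is a resorcylate pattern: C1/C7a/C7/C6 is an acetoacetate unit and C5/C4/C3a is an acrylate unit whose β-carbon bears the C3 stereocentre.
- The lactone C1–O2 bond is cut last in the analysis; the arene is then traced to a cyclohexane-1,3-dione, which is opened at C3a–C7a and C5–C6 into methyl acetoacetate and the (S)-γ-silyloxy enoate 14, a (3+3) Michael–Dieckmann annulation.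
- Enoate 14 comes from aldehyde 9 by D-proline-catalysed α-aminoxylation with in-flask olefination, which sets C3. Aldehyde 9 comes from 2-methylfuran (a masked 1,4-diketone) and 11-bromoundecan-1-ol.
- Ring order: carbocycle (step 9), aromatised (step 10), then the γ-lactone (step 12); the 1,4-diketone is unmasked last.

Key step: step 9

Remark on the chemistry: L-proline is known to give (R)-2-aminoxy aldehydes from linear aldehydes, so the (S) series needed here is assigned to D-proline.
Remark on the chemistry: the nitrogen fragment of the Cu(OAc)2-catalysed N–O cleavage in step 7 is assumed to leave as azobenzene (half an equivalent).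

**Route**

Step 1
Reactants: 1 11-bromoundecan-1-ol
Product: 2 (11-bromoundecyloxy)(tert-butyl)dimethylsilane
Conditions: TBSCl, imidazole, CH2Cl2, 0 °C → rt
Reagents that add atoms: tert-butyldimethylsilyl chloride, CC(C)(C)[Si](C)(C)Cl
Why: Standard silylation of a primary alcohol masks the hydroxyl proton so that the bromide can be used against an organolithium in the next step.

Step 2
Reactants: 3 2-methylfuran; 2 (11-bromoundecyloxy)(tert-butyl)dimethylsilane
Product: 5 tert-butyldimethyl{[11-(5-methylfuran-2-yl)undecyl]oxy}silane, via 5-methyl-2-furyllithium 4 (not isolated)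
Conditions: n-BuLi, THF, −78 → 0 °C; then 2, 0 °C → rt
Reagents that add atoms: none
Why: 2-Methylfuran is lithiated selectively at its free α-position and the furyllithium undergoes SN2 alkylation with the unhindered primary bromide.

Step 3
Reactants: 5 tert-butyldimethyl{[11-(5-methylfuran-2-yl)undecyl]oxy}silane
Product: 7 16-hydroxyhexadecane-2,5-dione, via hydroxy furan 6 (not isolated)
Conditions: 2 M H2SO4 (aq), 1,4-dioxane, 90 °C
Reagents that add atoms: water, O
Why: Aqueous acid protonates the 2,5-dialkylfuran at an α-carbon and water opens it to the 1,4-diketone (reverse Paal–Knorr hydrolysis), the primary silyl ether being hydrolysed under the same conditions.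

Step 4
Reactants: 7 16-hydroxyhexadecane-2,5-dione
Product: 8 11-{2-[2-(2-methyl-1,3-dioxolan-2-yl)ethyl]-1,3-dioxolan-2-yl}undecan-1-ol (16-hydroxyhexadecane-2,5-dione bis(ethylene ketal))
Conditions: HOCH2CH2OH (excess), TsOH·H2O (cat.), benzene, reflux (Dean–Stark)
Reagents that add atoms: ethylene glycol, OCCO
Why: Acid-catalysed ketalisation with azeotropic removal of water converts both ketones into 1,3-dioxolanes, the excess of glycol keeping the 1,4-diketone from closing back to the furan.

Step 5
Reactants: 8 11-{2-[2-(2-methyl-1,3-dioxolan-2-yl)ethyl]-1,3-dioxolan-2-yl}undecan-1-ol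
Product: 9 11-{2-[2-(2-methyl-1,3-dioxolan-2-yl)ethyl]-1,3-dioxolan-2-yl}undecanal (12,15-dioxohexadecanal bis(ethylene ketal))
Conditions: (COCl)2, DMSO, CH2Cl2, −78 °C; Et3N, −78 → 0 °C
Reagents that add atoms: none
Why: Swern oxidation stops cleanly at the aldehyde and is non-acidic after the amine quench, so both dioxolanes should survive.

Step 6
Reactants: 9 12,15-dioxohexadecanal bis(ethylene ketal); 10 trimethyl phosphonoacetate
Product: 12 methyl (S,E)-4-(N-phenylaminooxy)-14,17-dioxooctadec-2-enoate bis(ethylene ketal), via α-aminoxy aldehyde 11 (not isolated)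
Conditions: PhNO, D-proline (20 mol%), DMSO, rt; then 10, LiCl, DBU, MeCN, 0 °C
Reagents that add atoms: nitrosobenzene, O=Nc1ccccc1
Why: D-Proline forms the enamine of 9 and its carboxylic acid directs O-attack of nitrosobenzene to one face (α-aminoxylation), which should give the (S) aldehyde 11, the mirror image of the (R) product known from L-proline, and this is olefinated at once under Masamune–Roush Horner–Wadsworth–Emmons conditions to the E enoate before it can racemise.

Step 7
Reactants: 12 methyl (S,E)-4-(N-phenylaminooxy)-14,17-dioxooctadec-2-enoate bis(ethylene ketal)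
Product: 13 methyl (S,E)-4-hydroxy-14,17-dioxooctadec-2-enoate bis(ethylene ketal)
Conditions: Cu(OAc)2·H2O (30 mol%), MeOH, rt
Reagents that add atoms: none
Why: Divalent copper cleaves the weak N–O bond of the O-alkyl-N-phenylhydroxylamine under neutral conditions, without touching the enoate, the dioxolanes or the allylic stereocentre.

Step 8
Reactants: 13 methyl (S,E)-4-hydroxy-14,17-dioxooctadec-2-enoate bis(ethylene ketal)
Product: 14 methyl (S,E)-4-(tert-butyldimethylsilyloxy)-14,17-dioxooctadec-2-enoate bis(ethylene ketal)
Conditions: TBSCl, imidazole, DMF, rt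
Reagents that add atoms: tert-butyldimethylsilyl chloride, CC(C)(C)[Si](C)(C)Cl
Why: Silylation of the secondary allylic alcohol removes the free alkoxide that would otherwise interfere with the alkoxide-mediated annulation, and it leaves the stereocentre untouched.

Step 9
Reactants: 14 methyl (S,E)-4-(tert-butyldimethylsilyloxy)-14,17-dioxooctadec-2-enoate bis(ethylene ketal); 15 methyl acetoacetate
Product: 17 methyl 6-[(S)-1-(tert-butyldimethylsilyloxy)-11,14-dioxopentadecyl]-2,4-dioxocyclohexane-1-carboxylate bis(ethylene ketal) (ring C1 and C6 as a mixture), via Michael adduct 16 (not isolated)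
Conditions: 15 (1.5 equiv), NaOMe (1.3 equiv), MeOH, 0 °C → rt, then reflux; AcOH, 0 °C (to pH 5)
Reagents that add atoms: none
Why: The sodium enolate of methyl acetoacetate adds through its central carbon (future C7a) to the β-carbon of enoate 14 (future C3a); after proton transfer the methyl ketone enolate (future C6) acylates on the enoate-derived ester carbon (future C5) with loss of methoxide, and deprotonation of the resulting cyclic tricarbonyl pulls both equilibria forward. This is the classical Michael–Dieckmann (Michael–Claisen) annulation by which acetoacetates and crotonate-type esters give dihydroorsellinates. The carbocycle closes in a 6-exo-trig Claisen mode, and the other possible enolates could only close four-membered rings, so a single constitution is expected. The two new ring sp3 centres form without control, which does not matter because both become aromatic carbons in step 10; the (S) carbinol carbon is not made here and carries no acidic hydrogen once the conjugate addition has taken place. The selectivity needed is conjugate addition over γ-deprotonation of the γ-silyloxy enoate: acetoacetate is kept in excess over methoxide so that the cold Michael stage runs in a medium buffered at the acidity of the β-keto ester, heat is applied only afterwards, and matched methyl esters and methoxide exclude ester scrambling.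

Step 10
Reactants: 17 methyl 6-[(S)-1-(tert-butyldimethylsilyloxy)-11,14-dioxopentadecyl]-2,4-dioxocyclohexane-1-carboxylate bis(ethylene ketal)
Product: 18 methyl 2-[(S)-1-(tert-butyldimethylsilyloxy)-11,14-dioxopentadecyl]-4,6-dihydroxybenzoate bis(ethylene ketal)
Conditions: DDQ (1.5 equiv), dry 1,4-dioxane, rt → 60 °C
Reagents that add atoms: none
Why: DDQ abstracts hydride from the enolised cyclohexane-1,3-dione and loss of a proton gives the trione tautomer of the arene, which enolises irreversibly to the resorcylate (quinone dehydrogenation), the silyl ether and the dioxolanes being inert in dry dioxane.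

Step 11
Reactants: 18 methyl 2-[(S)-1-(tert-butyldimethylsilyloxy)-11,14-dioxopentadecyl]-4,6-dihydroxybenzoate bis(ethylene ketal)
Product: 19 methyl 2-[(S)-1-(tert-butyldimethylsilyloxy)-11,14-dioxopentadecyl]-4,6-dimethoxybenzoate bis(ethylene ketal)
Conditions: MeI (excess), K2CO3, DMF, 40 °C
Reagents that add atoms: iodomethane, CI
Why: Williamson methylation of both phenols, in which the hydrogen-bonded ortho-hydroxyl needs the excess of MeI and warm DMF, conditions that the silyl ether, the ester and the dioxolanes tolerate.

Step 12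
Reactants: 19 methyl 2-[(S)-1-(tert-butyldimethylsilyloxy)-11,14-dioxopentadecyl]-4,6-dimethoxybenzoate bis(ethylene ketal)
Product: 21 (S)-3-(10,13-dioxotetradecyl)-5,7-dimethoxyisobenzofuran-1(3H)-one bis(ethylene ketal), via hydroxy ester 20 (not isolated)
Conditions: Bu4NF, THF, 0 °C → rt
Reagents that add atoms: none
Why: Fluoride cleaves the Si–O bond and the benzylic alkoxide so formed acylates on the neighbouring methyl ester in a 5-exo-trig lactonisation, which leaves the C3–O bond and hence the (S) configuration untouched.

Step 13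
Reactants: 21 (S)-3-(10,13-dioxotetradecyl)-5,7-dimethoxyisobenzofuran-1(3H)-one bis(ethylene ketal)
Product: 22 CJ-13,015, (S)-3-(10,13-dioxotetradecyl)-5,7-dimethoxyisobenzofuran-1(3H)-one
Conditions: 1 M HCl (aq), THF, rt
Reagents that add atoms: water, O
Why: Dilute aqueous acid hydrolyses both dioxolanes to the 1,4-diketone, while the lactone, the aryl methyl ethers and the C3 centre (both methoxy groups are meta to it, so it does not ionise) are stable.

**Compound list**

1 | 11-bromoundecan-1-ol | OCCCCCCCCCCCBr | starting material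
2 | (11-bromoundecyloxy)(tert-butyl)dimethylsilane | CC(C)(C)[Si](C)(C)OCCCCCCCCCCCBr | intermediate
3 | 2-methylfuran | Cc1ccco1 | starting material
4 | 5-methyl-2-furyllithium | [Li]c1ccc(C)o1 | intermediate
5 | tert-butyldimethyl{[11-(5-methylfuran-2-yl)undecyl]oxy}silane | Cc1ccc(CCCCCCCCCCCO[Si](C)(C)C(C)(C)C)o1 | intermediate
6 | 11-(5-methylfuran-2-yl)undecan-1-ol | Cc1ccc(CCCCCCCCCCCO)o1 | intermediate
7 | 16-hydroxyhexadecane-2,5-dione | CC(=O)CCC(=O)CCCCCCCCCCCO | intermediate
8 | 11-{2-[2-(2-methyl-1,3-dioxolan-2-yl)ethyl]-1,3-dioxolan-2-yl}undecan-1-ol | OCCCCCCCCCCCC1(CCC2(C)OCCO2)OCCO1 | intermediate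
9 | 11-{2-[2-(2-methyl-1,3-dioxolan-2-yl)ethyl]-1,3-dioxolan-2-yl}undecanal | O=CCCCCCCCCCCC1(CCC2(C)OCCO2)OCCO1 | intermediate
10 | trimethyl phosphonoacetate | COC(=O)CP(=O)(OC)OC | starting material
11 | (S)-2-(N-phenylaminooxy)-12,15-dioxohexadecanal bis(ethylene ketal) | O=C[C@H](CCCCCCCCCC1(CCC2(C)OCCO2)OCCO1)ONc3ccccc3 | intermediate
12 | methyl (S,E)-4-(N-phenylaminooxy)-14,17-dioxooctadec-2-enoate bis(ethylene ketal) | COC(=O)/C=C/[C@H](CCCCCCCCCC1(CCC2(C)OCCO2)OCCO1)ONc3ccccc3 | intermediate
13 | methyl (S,E)-4-hydroxy-14,17-dioxooctadec-2-enoate bis(ethylene ketal) | COC(=O)/C=C/[C@H](CCCCCCCCCC1(CCC2(C)OCCO2)OCCO1)O | intermediate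
14 | methyl (S,E)-4-(tert-butyldimethylsilyloxy)-14,17-dioxooctadec-2-enoate bis(ethylene ketal) | COC(=O)/C=C/[C@H](CCCCCCCCCC1(CCC2(C)OCCO2)OCCO1)O[Si](C)(C)C(C)(C)C | intermediate
15 | methyl acetoacetate | CC(=O)CC(=O)OC | starting material
16 | dimethyl 2-acetyl-3-[(S)-1-(tert-butyldimethylsilyloxy)-11,14-dioxopentadecyl]pentanedioate bis(ethylene ketal) | COC(=O)CC([C@H](CCCCCCCCCC1(CCC2(C)OCCO2)OCCO1)O[Si](C)(C)C(C)(C)C)C(C(C)=O)C(=O)OC | intermediate
17 | methyl 6-[(S)-1-(tert-butyldimethylsilyloxy)-11,14-dioxopentadecyl]-2,4-dioxocyclohexane-1-carboxylate bis(ethylene ketal) | COC(=O)C1C(=O)CC(=O)CC1[C@H](CCCCCCCCCC2(CCC3(C)OCCO3)OCCO2)O[Si](C)(C)C(C)(C)C | intermediate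
18 | methyl 2-[(S)-1-(tert-butyldimethylsilyloxy)-11,14-dioxopentadecyl]-4,6-dihydroxybenzoate bis(ethylene ketal) | COC(=O)c1c(O)cc(O)cc1[C@H](CCCCCCCCCC2(CCC3(C)OCCO3)OCCO2)O[Si](C)(C)C(C)(C)C | intermediate
19 | methyl 2-[(S)-1-(tert-butyldimethylsilyloxy)-11,14-dioxopentadecyl]-4,6-dimethoxybenzoate bis(ethylene ketal) | COC(=O)c1c(OC)cc(OC)cc1[C@H](CCCCCCCCCC2(CCC3(C)OCCO3)OCCO2)O[Si](C)(C)C(C)(C)C | intermediate
20 | methyl 2-[(S)-1-hydroxy-11,14-dioxopentadecyl]-4,6-dimethoxybenzoate bis(ethylene ketal) | COC(=O)c1c(OC)cc(OC)cc1[C@H](CCCCCCCCCC2(CCC3(C)OCCO3)OCCO2)O | intermediate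
21 | (S)-3-(10,13-dioxotetradecyl)-5,7-dimethoxyisobenzofuran-1(3H)-one bis(ethylene ketal) | COc1cc(OC)c2c(c1)[C@H](CCCCCCCCCC3(CCC4(C)OCCO4)OCCO3)OC2=O | intermediate
22 | CJ-13,015, (S)-3-(10,13-dioxotetradecyl)-5,7-dimethoxyisobenzofuran-1(3H)-one | COc1cc(OC)c2c(c1)[C@H](CCCCCCCCCC(=O)CCC(C)=O)OC2=O | target

**Step count**

Total step count: 13. Longest linear sequence: 13 steps (1 → 22).

**Steps most likely to fail**

Step 9. The γ-hydrogen of enoate 14 may be removed before conjugate addition, which would erode the C3 configuration or isomerise the enoate. Addition at the γ-branched β-carbon may also be slow, and methoxide may strip the silyl group at reflux. The fallback tethers the nucleophile; it sets out from 13 and comes back at 21.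
- Alcohol 13 would be acetoacetylated with 2,2,6-trimethyl-4H-1,3-dioxin-4-one in toluene at 110 °C (trapping of acetylketene) to give the acetoacetate ester F1.
- Cs2CO3 in MeCN at 0 °C would then deliver the acetoacetate carbon intramolecularly to the enoate β-carbon (5-exo-trig Michael addition). This forms C3a–C7a and the γ-lactone together, giving the α-acetyl butyrolactone F2.
- NaOMe in MeOH would close the carbocycle by Claisen condensation of the acetyl methyl group on the CH2CO2Me ester, giving the bicyclic lactone trione F3.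
- DDQ in dioxane would aromatise this to the 5,7-dihydroxyphthalide F4, and MeI with K2CO3 would give 21.

Step 10. Hydride abstraction from the enolised trione may be incomplete or unselective, and the acidic hydroquinone formed may begin to open the dioxolanes. The fallback replaces hydride abstraction by a selenoxide elimination; it sets out from 17 and comes back at 18.
- Double deprotonation of 17 with LDA (2.2 equiv) in THF at −78 °C and quenching with PhSeBr should selenate the ester-bearing ring carbon, the more reactive site of the dianion, to give the selenide F5.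
- Oxidation with aqueous H2O2 and pyridine in CH2Cl2 at 0 °C → rt would give the selenoxide, which eliminates syn towards the neighbouring ring C–H; the resulting dienone tautomerises to 18.

Step 6. The α-aminoxy aldehyde may lose configuration or fragment at its N–O bond under the basic olefination, and nitrosobenzene may be attacked at nitrogen instead of oxygen. The fallback uses a different oxygen electrophile and a neutral olefination; it sets out from 9 and comes back at 13.
- Aldehyde 9 would be α-benzoyloxylated with benzoyl peroxide, (S)-2-(triphenylmethyl)pyrrolidine (10 mol%) and a little hydroquinone in THF at 0 °C. On the steric-shielding model this catalyst is expected to give the (S) product, the isolable α-benzoyloxy aldehyde F6.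
- Wittig reaction with Ph3P=CHCO2Me in CH2Cl2 at rt would give the γ-benzoyloxy enoate F7.
- K2CO3 in MeOH at 0 °C would remove the benzoate to give 13.

Further compounds
F1 | step 9 | methyl (S,E)-4-(3-oxobutanoyloxy)-14,17-dioxooctadec-2-enoate bis(ethylene ketal) | COC(=O)/C=C/[C@H](CCCCCCCCCC1(CCC2(C)OCCO2)OCCO1)OC(=O)CC(C)=O
F2 | step 9 | methyl 2-{(2S)-4-acetyl-2-(9-{2-[2-(2-methyl-1,3-dioxolan-2-yl)ethyl]-1,3-dioxolan-2-yl}nonyl)-5-oxooxolan-3-yl}acetate | COC(=O)CC1C(C(C)=O)C(=O)O[C@H]1CCCCCCCCCC2(CCC3(C)OCCO3)OCCO2
F3 | step 9 | (3S)-3-(10,13-dioxotetradecyl)-3a,4-dihydroisobenzofuran-1,5,7(3H,6H,7aH)-trione bis(ethylene ketal) | O=C1CC(=O)C2C(C1)[C@H](CCCCCCCCCC3(CCC4(C)OCCO4)OCCO3)OC2=O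
F4 | step 9 | (S)-3-(10,13-dioxotetradecyl)-5,7-dihydroxyisobenzofuran-1(3H)-one bis(ethylene ketal) | Oc1cc(O)c2c(c1)[C@H](CCCCCCCCCC3(CCC4(C)OCCO4)OCCO3)OC2=O
F5 | step 10 | methyl 6-[(S)-1-(tert-butyldimethylsilyloxy)-11,14-dioxopentadecyl]-2,4-dioxo-1-(phenylselanyl)cyclohexane-1-carboxylate bis(ethylene ketal) | COC(=O)C1([Se]c2ccccc2)C(=O)CC(=O)CC1[C@H](CCCCCCCCCC3(CCC4(C)OCCO4)OCCO3)O[Si](C)(C)C(C)(C)C
F6 | step 6 | (S)-2-(benzoyloxy)-12,15-dioxohexadecanal bis(ethylene ketal) | O=C[C@H](CCCCCCCCCC1(CCC2(C)OCCO2)OCCO1)OC(=O)c3ccccc3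
F7 | step 6 | methyl (S,E)-4-(benzoyloxy)-14,17-dioxooctadec-2-enoate bis(ethylene ketal) | COC(=O)/C=C/[C@H](CCCCCCCCCC1(CCC2(C)OCCO2)OCCO1)OC(=O)c3ccccc3
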